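The cyclohexane ring (C1–C5 and C10; C4 bears CH3 and the lactone carbonyl C19, C10 bears CH3 and the furyl ketone C9, C5 is the ring-fusion CH) is cut at C4–C5 and C1–C10. The feature exploited is the side chain C5–C6(O)–C7(OAc)–C8(=O)–CH3: it is C1–C5 of 5-deoxy-D-ribose, and O7 can carry C19 as an ester tether (a δ-lactone, isomeric with the target's C19–O6 γ-lactone). One intramolecular Diels–Alder reaction of the (Z)-2-methylpenta-2,4-dienoate on O7 with the (E)-enone C5=C10 then forms both bonds, both rings and the stereocentres C4, C5 and C10. The precursor is this ester, with O6 and O8 locked in a silylene chair.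

Key step: step 11

Remark (atom labels): C1–C3 are the ring CH2 carbons from C10 to C4; O6, O7 and O8 are the oxygens on C6, C7 and C8; the other labels are as in the paragraph above.
Remark (assumptions): 5-deoxy-D-ribose 14, phosphonate 9, 3-bromobutan-2-one 1 and furan-3-ylmethanol 4 are taken as catalogue compounds; 14 is written as the open-chain aldehyde although it exists mainly as the furanose.
Remark (design): O6 and O8 are masked together as one cyclic di-tert-butylsilylene instead of two different acyclic silyl ethers. A 1,3-diol silylene goes onto the ribo-triol without any need to tell three secondary hydroxyls apart and leaves only O7 free for the tether. Its chair holds C5 and O7 gauche and puts O6 on the enone face away from the diene, and it cannot migrate to O7 during acylation. The price is one site-selective silylation after the cycloaddition (step 14).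
Remark (stereochemistry): the adduct needed is C4 S, C5 R, C10 S with C6 S; D-ribose, the (Z)-dienoate and the (E)-enone are the combination that gives it, and every centre of the key-step precursor and product was checked against the target. The C8 centre is carried from ribose and erased in step 17.

Step 1
Reactants: 1 3-bromobutan-2-one
Product: 3 3-(triphenyl-λ5-phosphanylidene)butan-2-one, via phosphonium bromide 2 (not isolated)
Conditions: PPh3, PhMe, 80 °C; then 2 M NaOH, CH2Cl2, rt
Reagents that add atoms: triphenylphosphine, c1ccc(cc1)P(c1ccccc1)c1ccccc1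
Why: SN2 quaternisation of the phosphine by the α-bromo ketone and deprotonation of the acidic α-CH give the acyl-stabilised ylide (phosphonium salt formation and ylide generation).

Step 2
Reactants: 4 furan-3-ylmethanol
Product: 5 3-(bromomethyl)furan
Conditions: PBr3, Et2O, 0 °C
Reagents that add atoms: phosphorus tribromide, BrP(Br)Br
Why: Bromination of a primary, benzylic-type alcohol with PBr3 is an SN2 displacement of the intermediate phosphite ester and should be clean at 0 °C; the labile bromide is used at once as a dried ether solution.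

Step 3
Reactants: 3 3-(triphenyl-λ5-phosphanylidene)butan-2-one; 5 3-(bromomethyl)furan
Product: 7 1-(furan-3-yl)-4-(triphenyl-λ5-phosphanylidene)pentan-3-one, via ylide enolate 6 (not isolated)
Conditions: n-BuLi, THF, −78 °C; then 5, −78 → 0 °C
Reagents that add atoms: none
Why: Deprotonation of the acetyl methyl group gives the ylide anion, which should be C-alkylated at that terminal carbon by the reactive furylmethyl bromide (γ-alkylation of a β-keto phosphorane).

Step 4
Reactants: 8 acrolein; 9 ethyl 2-[bis(2,2,2-trifluoroethoxy)phosphoryl]propanoate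
Product: 11 ethyl (2Z)-2-methylpenta-2,4-dienoate, via potassium phosphonate carbanion 10 (not isolated)
Conditions: KN(SiMe3)2, 18-crown-6, THF, −78 °C; then 8
Reagents that add atoms: none
Why: Still–Gennari olefination: the electron-poor bis(trifluoroethyl) phosphonate with a dissociated potassium counter-ion eliminates fast from the first-formed adduct, so the (Z)-alkene (ester cis to the vinyl group) should form under kinetic control.

Step 5
Reactants: 11 ethyl (2Z)-2-methylpenta-2,4-dienoate
Product: 13 (2Z)-2-methylpenta-2,4-dienoic acid, via lithium dienoate 12 (not isolated)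
Conditions: LiOH·H2O, THF/H2O, 0 °C → rt; then 1 M HCl, 0 °C
Reagents that add atoms: lithium hydroxide, [Li+].[OH-]
Why: Saponification of the ethyl ester at low temperature followed by acidification should free the acid without touching the alkene geometry (base-mediated ester hydrolysis); the acid is stored cold with BHT.

Step 6
Reactants: 14 5-deoxy-D-ribose
Product: 15 (2R,3R,4R)-1,1-bis(ethylsulfanyl)pentane-2,3,4-triol
Conditions: EtSH, conc. HCl, 0 °C
Reagents that add atoms: ethanethiol, CCS
Why: Acid-catalysed dithioacetal formation (the classical thioacetalisation of aldoses) captures the open-chain aldehyde form, so C5 is masked while O6, O7 and O8 become free secondary hydroxyls; no stereocentre is touched.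

Step 7
Reactants: 15 (2R,3R,4R)-1,1-bis(ethylsulfanyl)pentane-2,3,4-triol
Product: 16 (4R,5R,6R)-4-[bis(ethylsulfanyl)methyl]-2,2-di-tert-butyl-6-methyl-1,3,2-dioxasilinan-5-ol
Conditions: t-Bu2Si(OTf)2, 2,6-lutidine, CH2Cl2, −40 → 0 °C
Reagents that add atoms: di-tert-butylsilyl bis(trifluoromethanesulfonate), CC(C)(C)[Si](OS(=O)(=O)C(F)(F)F)(OS(=O)(=O)C(F)(F)F)C(C)(C)C
Why: Cyclic silylene protection of a diol: the bis-triflate should bridge the 1,3-related O6 and O8 as a six-membered dioxasilinane, not a strained five-membered 1,2-silylene, and in the ribo series this chair carries the dithioacetal carbon, O7–H and the methyl group all equatorial, so only O7 stays free.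

Step 8
Reactants: 16 (4R,5R,6R)-4-[bis(ethylsulfanyl)methyl]-2,2-di-tert-butyl-6-methyl-1,3,2-dioxasilinan-5-ol
Product: 17 (4R,5R,6R)-2,2-di-tert-butyl-5-hydroxy-6-methyl-1,3,2-dioxasilinane-4-carbaldehyde
Conditions: I2, NaHCO3, acetone/H2O, 0 °C
Reagents that add atoms: water, O
Why: Iodine-promoted hydrolysis of the dithioacetal (dethioacetalisation) under bicarbonate buffering should unmask the aldehyde while the silylene survives, and the α-centre C6, already in its stable equatorial arrangement, has no driving force to epimerise.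

Step 9
Reactants: 17 (4R,5R,6R)-2,2-di-tert-butyl-5-hydroxy-6-methyl-1,3,2-dioxasilinane-4-carbaldehyde; 7 1-(furan-3-yl)-4-(triphenyl-λ5-phosphanylidene)pentan-3-one
Product: 18 (4E)-5-[(4S,5R,6R)-2,2-di-tert-butyl-5-hydroxy-6-methyl-1,3,2-dioxasilinan-4-yl]-1-(furan-3-yl)-4-methylpent-4-en-3-one
Conditions: PhMe, 80 °C
Reagents that add atoms: none
Why: Wittig olefination with an α-methyl acyl-stabilised ylide under neutral conditions should give the (E)-trisubstituted enone (C9 trans to C6), and the free O7–H cannot add to the enone because only an oxetane would result.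

Step 10
Reactants: 18 (4E)-5-[(4S,5R,6R)-2,2-di-tert-butyl-5-hydroxy-6-methyl-1,3,2-dioxasilinan-4-yl]-1-(furan-3-yl)-4-methylpent-4-en-3-one; 13 (2Z)-2-methylpenta-2,4-dienoic acid
Product: 20 (4S,5R,6R)-2,2-di-tert-butyl-4-[(1E)-5-(furan-3-yl)-2-methyl-3-oxopent-1-en-1-yl]-6-methyl-1,3,2-dioxasilinan-5-yl (2Z)-2-methylpenta-2,4-dienoate, via mixed anhydride 19 (not isolated)
Conditions: 13, 2,4,6-Cl3C6H2COCl, Et3N, PhMe, 0 °C; then 18, DMAP, 0 °C → rt
Reagents that add atoms: none
Why: Yamaguchi esterification: the mixed anhydride of 13 acylates the equatorial O7–H under DMAP catalysis at low temperature, conditions of the kind used to transfer (Z)-2-methylalk-2-enoyl (angeloyl) groups without loss of geometry, and the cyclic silylene rules out silyl migration to O7.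

Step 11
Reactants: 20 (4S,5R,6R)-2,2-di-tert-butyl-4-[(1E)-5-(furan-3-yl)-2-methyl-3-oxopent-1-en-1-yl]-6-methyl-1,3,2-dioxasilinan-5-yl (2Z)-2-methylpenta-2,4-dienoate
Product: 21 cis-fused cyclohexene δ-lactone adduct with the silylene on O6/O8 (C4 S; C5 R; C10 S; C6 S; C7 R; C8 R)
Conditions: PhMe (0.005 M), BHT, sealed tube, 180 °C
Reagents that add atoms: none
Why: Concerted thermal intramolecular [4+2] cycloaddition of an ester-tethered 1,3,9-decatriene, in which the diene C1–C4 adds suprafacially to the enone C5=C10 and forms C4–C5 and C1–C10; the closest known reaction type is the ester-tethered type 1 intramolecular Diels–Alder reaction of a (Z)-diene. The cyclohexene ring is closed by the cycloaddition itself, and the δ-lactone is closed by the same C4–C5 bond, which joins the two ends of the four-atom tether C19–O7–C7–C6 (a fused, not bridged, bicycle). C4 is controlled by the (Z)-geometry of the diene: the tether sits on the inside position, so C6 must be exo and only the cis-fused bicycle with C19 cis to C6 can form. C10 is controlled by the (E)-geometry of the enone, which is transferred suprafacially and puts the methyl group cis to C6 and the ketone C9 endo; C5 is controlled by allylic 1,3-strain, since the C10 methyl group holds the axial H6 in the enone plane, so the diene on C7 reaches one face while the ring oxygen O6 covers the other. The step needs this facial selectivity and it needs ring closure to outrun Z to E isomerisation and dimerisation of the dienoate; the first is secured by the silylene chair, which also fixes C5 and O7 gauche as the lactone requires, the second by high dilution, exclusion of light and acid, and a radical inhibitor. The ester carbonyl C19 is twisted out of the diene plane in the transition state, which softens the mismatch of two acceptor-substituted partners, but two quaternary centres are made and this is where the route carries its risk.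

Step 12
Reactants: 21 cis-fused cyclohexene δ-lactone adduct with the silylene on O6/O8
Product: 22 2,3-dihydro adduct (cyclohexane δ-lactone with the silylene on O6/O8; configurations unchanged)
Conditions: KO2C–N=N–CO2K, AcOH, MeOH/CH2Cl2, 0 °C → rt
Reagents that add atoms: none
Why: Diimide reduction: HN=NH generated in situ transfers two hydrogens syn through a six-membered transition state to the unpolarised cis-disubstituted ring alkene only, so the furan, the ketone and the lactone should be untouched and no stereocentre is created.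

Step 13
Reactants: 22 2,3-dihydro adduct (cyclohexane δ-lactone with the silylene on O6/O8)
Product: 24 (3S,3aR,4S,7aS)-3-[(1R,2R)-1,2-dihydroxypropyl]-4-[3-(furan-3-yl)propanoyl]-4,7a-dimethylhexahydro-2-benzofuran-1(3H)-one, via δ-lactone diol 23 (not isolated)
Conditions: HF·pyridine, THF, 0 °C → rt; then DBU (cat.), CH2Cl2, rt
Reagents that add atoms: none
Why: Fluoride-mediated desilylation cleaves both Si–O bonds, and base-catalysed translactonisation (a 1,2-acyl shift through the bicyclic ortho-acid) should then move C19 from O7 to O6, giving the less strained five-membered lactone of the target; no stereocentre is touched.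

Step 14
Reactants: 24 (3S,3aR,4S,7aS)-3-[(1R,2R)-1,2-dihydroxypropyl]-4-[3-(furan-3-yl)propanoyl]-4,7a-dimethylhexahydro-2-benzofuran-1(3H)-one
Product: 25 (3S,3aR,4S,7aS)-3-[(1S,2R)-2-{[tert-butyl(dimethyl)silyl]oxy}-1-hydroxypropyl]-4-[3-(furan-3-yl)propanoyl]-4,7a-dimethylhexahydro-2-benzofuran-1(3H)-one
Conditions: TBSCl, imidazole, DMF, 0 °C
Reagents that add atoms: tert-butyldimethylsilyl chloride, CC(C)(C)[Si](C)(C)Cl
Why: Site-selective silyl ether formation: TBSCl should react at the unhindered methyl carbinol O8 and not at O7, which is flanked by C6 of the bicyclic lactone with its two neighbouring quaternary carbons.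

Step 15
Reactants: 25 (3S,3aR,4S,7aS)-3-[(1S,2R)-2-{[tert-butyl(dimethyl)silyl]oxy}-1-hydroxypropyl]-4-[3-(furan-3-yl)propanoyl]-4,7a-dimethylhexahydro-2-benzofuran-1(3H)-one
Product: 26 (3S,3aR,4S,7aS)-3-[(1S,2R)-1-(acetyloxy)-2-{[tert-butyl(dimethyl)silyl]oxy}propyl]-4-[3-(furan-3-yl)propanoyl]-4,7a-dimethylhexahydro-2-benzofuran-1(3H)-one
Conditions: Ac2O, DMAP (cat.), pyridine, CH2Cl2, rt
Reagents that add atoms: acetic anhydride, CC(=O)OC(C)=O
Why: DMAP-catalysed acetylation (nucleophilic acyl-transfer catalysis) of the only remaining hydroxyl, the hindered O7–H.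

Step 16
Reactants: 26 (3S,3aR,4S,7aS)-3-[(1S,2R)-1-(acetyloxy)-2-{[tert-butyl(dimethyl)silyl]oxy}propyl]-4-[3-(furan-3-yl)propanoyl]-4,7a-dimethylhexahydro-2-benzofuran-1(3H)-one
Product: 27 (3S,3aR,4S,7aS)-3-[(1R,2R)-1-(acetyloxy)-2-hydroxypropyl]-4-[3-(furan-3-yl)propanoyl]-4,7a-dimethylhexahydro-2-benzofuran-1(3H)-one
Conditions: HF·pyridine, pyridine, THF, 0 °C → rt
Reagents that add atoms: none
Why: Desilylation with buffered HF·pyridine is weakly acidic, so the neighbouring acetate should stay on O7 instead of migrating to O8 as it could with basic fluoride sources, and the furan tolerates these conditions.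

Step 17
Reactants: 27 (3S,3aR,4S,7aS)-3-[(1R,2R)-1-(acetyloxy)-2-hydroxypropyl]-4-[3-(furan-3-yl)propanoyl]-4,7a-dimethylhexahydro-2-benzofuran-1(3H)-one
Product: 28 (3S,3aR,4S,7aS)-3-[(1S)-1-(acetyloxy)-2-oxopropyl]-4-[3-(furan-3-yl)propanoyl]-4,7a-dimethylhexahydro-2-benzofuran-1(3H)-one (CNP0170401.2)
Conditions: DMP, NaHCO3, CH2Cl2, 0 °C → rt
Reagents that add atoms: none
Why: Dess–Martin oxidation converts the C8 carbinol into the methyl ketone under buffered, near-neutral conditions, so the α-acetoxy centre C7 should not epimerise and the β-acyloxy ketone should not eliminate.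

Compound list
1 | 3-bromobutan-2-one | CC(Br)C(C)=O | starting material
2 | (3-oxobutan-2-yl)triphenylphosphonium bromide | CC(C(C)=O)[P+](c1ccccc1)(c1ccccc1)c1ccccc1.[Br-] | intermediate
3 | 3-(triphenyl-λ5-phosphanylidene)butan-2-one | CC(=O)C(C)=P(c1ccccc1)(c1ccccc1)c1ccccc1 | intermediate
4 | furan-3-ylmethanol | OCc1ccoc1 | starting material
5 | 3-(bromomethyl)furan | BrCc1ccoc1 | intermediate
6 | lithium 3-(triphenyl-λ5-phosphanylidene)but-1-en-2-olate (ylide enolate) | [Li]OC(=C)C(C)=P(c1ccccc1)(c1ccccc1)c1ccccc1 | intermediate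
7 | 1-(furan-3-yl)-4-(triphenyl-λ5-phosphanylidene)pentan-3-one | CC(=P(c1ccccc1)(c1ccccc1)c1ccccc1)C(=O)CCc1ccoc1 | intermediate
8 | acrolein (prop-2-enal) | C=CC=O | starting material
9 | ethyl 2-[bis(2,2,2-trifluoroethoxy)phosphoryl]propanoate | CCOC(=O)C(C)P(=O)(OCC(F)(F)F)OCC(F)(F)F | starting material
10 | potassium salt of the α-carbanion of 9 | CCOC(=O)[C-](C)P(=O)(OCC(F)(F)F)OCC(F)(F)F.[K+] | intermediate
11 | ethyl (2Z)-2-methylpenta-2,4-dienoate | C=C/C=C(/C)C(=O)OCC | intermediate
12 | lithium (2Z)-2-methylpenta-2,4-dienoate | C=C/C=C(/C)C(=O)[O-].[Li+] | intermediate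
13 | (2Z)-2-methylpenta-2,4-dienoic acid | C=C/C=C(/C)C(=O)O | intermediate
14 | 5-deoxy-D-ribose, (2R,3R,4R)-2,3,4-trihydroxypentanal | O=C[C@H](O)[C@H](O)[C@H](O)C | starting material
15 | (2R,3R,4R)-1,1-bis(ethylsulfanyl)pentane-2,3,4-triol | CCSC(SCC)[C@H](O)[C@H](O)[C@H](O)C | intermediate
16 | (4R,5R,6R)-4-[bis(ethylsulfanyl)methyl]-2,2-di-tert-butyl-6-methyl-1,3,2-dioxasilinan-5-ol | CCSC(SCC)[C@@H]1O[Si](C(C)(C)C)(C(C)(C)C)O[C@H](C)[C@H]1O | intermediate
17 | (4R,5R,6R)-2,2-di-tert-butyl-5-hydroxy-6-methyl-1,3,2-dioxasilinane-4-carbaldehyde | O=C[C@@H]1O[Si](C(C)(C)C)(C(C)(C)C)O[C@H](C)[C@H]1O | intermediate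
18 | (4E)-5-[(4S,5R,6R)-2,2-di-tert-butyl-5-hydroxy-6-methyl-1,3,2-dioxasilinan-4-yl]-1-(furan-3-yl)-4-methylpent-4-en-3-one | O=C(CCc1ccoc1)/C(C)=C/[C@@H]1O[Si](C(C)(C)C)(C(C)(C)C)O[C@H](C)[C@H]1O | intermediate
19 | (2Z)-2-methylpenta-2,4-dienoic 2,4,6-trichlorobenzoic anhydride | C=C/C=C(/C)C(=O)OC(=O)c1c(Cl)cc(Cl)cc1Cl | intermediate
20 | (4S,5R,6R)-2,2-di-tert-butyl-4-[(1E)-5-(furan-3-yl)-2-methyl-3-oxopent-1-en-1-yl]-6-methyl-1,3,2-dioxasilinan-5-yl (2Z)-2-methylpenta-2,4-dienoate (key-step precursor) | O=C(CCc1ccoc1)/C(C)=C/[C@@H]1O[Si](C(C)(C)C)(C(C)(C)C)O[C@H](C)[C@H]1OC(=O)C(/C)=C\C=C | intermediate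
21 | Diels–Alder adduct (key-step product): cyclohexene ring (C1–C5 and C10, C2=C3) cis-fused at C4–C5 to the δ-lactone C19(=O)–O7–C7–C6, which is trans-fused at C6–C7 to the O6,O8-di-tert-butylsilylene ring; CH3 on C4, CH3 and 3-(furan-3-yl)propanoyl on C10, CH3 on C8; C4 S, C5 R, C10 S, C6 S, C7 R, C8 R | C[C@H]1O[Si](C(C)(C)C)(C(C)(C)C)O[C@@H]2[C@@H]1OC(=O)[C@@]3(C)C=CC[C@](C)(C(=O)CCc4ccoc4)[C@@H]23 | intermediate
22 | 2,3-dihydro derivative of 21 (cyclohexane ring), configurations unchanged | C[C@H]1O[Si](C(C)(C)C)(C(C)(C)C)O[C@@H]2[C@@H]1OC(=O)[C@@]3(C)CCC[C@](C)(C(=O)CCc4ccoc4)[C@@H]23 | intermediate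
23 | δ-lactone diol: 22 without the silylene, free O6–H and O8–H, C19 still on O7 | C[C@@H](O)[C@H]1OC(=O)[C@@]2(C)CCC[C@](C)(C(=O)CCc3ccoc3)[C@H]2[C@@H]1O | intermediate
24 | (3S,3aR,4S,7aS)-3-[(1R,2R)-1,2-dihydroxypropyl]-4-[3-(furan-3-yl)propanoyl]-4,7a-dimethylhexahydro-2-benzofuran-1(3H)-one | C[C@@H](O)[C@@H](O)[C@H]1OC(=O)[C@@]2(C)CCC[C@](C)(C(=O)CCc3ccoc3)[C@@H]12 | intermediate
25 | (3S,3aR,4S,7aS)-3-[(1S,2R)-2-{[tert-butyl(dimethyl)silyl]oxy}-1-hydroxypropyl]-4-[3-(furan-3-yl)propanoyl]-4,7a-dimethylhexahydro-2-benzofuran-1(3H)-one | C[C@@H](O[Si](C)(C)C(C)(C)C)[C@@H](O)[C@H]1OC(=O)[C@@]2(C)CCC[C@](C)(C(=O)CCc3ccoc3)[C@@H]12 | intermediate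
26 | (3S,3aR,4S,7aS)-3-[(1S,2R)-1-(acetyloxy)-2-{[tert-butyl(dimethyl)silyl]oxy}propyl]-4-[3-(furan-3-yl)propanoyl]-4,7a-dimethylhexahydro-2-benzofuran-1(3H)-one | CC(=O)O[C@H]([C@@H](C)O[Si](C)(C)C(C)(C)C)[C@H]1OC(=O)[C@@]2(C)CCC[C@](C)(C(=O)CCc3ccoc3)[C@@H]12 | intermediate
27 | (3S,3aR,4S,7aS)-3-[(1R,2R)-1-(acetyloxy)-2-hydroxypropyl]-4-[3-(furan-3-yl)propanoyl]-4,7a-dimethylhexahydro-2-benzofuran-1(3H)-one | CC(=O)O[C@H]([C@@H](C)O)[C@H]1OC(=O)[C@@]2(C)CCC[C@](C)(C(=O)CCc3ccoc3)[C@@H]12 | intermediate
28 | (3S,3aR,4S,7aS)-3-[(1S)-1-(acetyloxy)-2-oxopropyl]-4-[3-(furan-3-yl)propanoyl]-4,7a-dimethylhexahydro-2-benzofuran-1(3H)-one (CNP0170401.2) | CC(=O)O[C@H](C(C)=O)[C@H]1OC(=O)[C@@]2(C)CCC[C@](C)(C(=O)CCc3ccoc3)[C@@H]12 | target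

Total step count: 17.
Longest linear sequence: 12 steps (steps 6–17, from 14 to 28).

Steps most likely to fail

1. Step 11. The cycloaddition may be too slow, because both partners carry acceptor groups and two quaternary centres are formed; thermal Z to E isomerisation or oligomerisation of the dienoate could then overtake ring closure. The fallback sets out from 17 and returns at 21. Wittig reaction of 17 with 2-(triphenyl-λ5-phosphanylidene)propanal (PhMe, 90 °C) would give (2E)-3-[(4S,5R,6R)-2,2-di-tert-butyl-5-hydroxy-6-methyl-1,3,2-dioxasilinan-4-yl]-2-methylprop-2-enal F1. Yamaguchi esterification with 13 through 19 would give its (2Z)-2-methylpenta-2,4-dienoate F2. The enal is a smaller and more electrophilic dienophile than the ketone, and with no furan on board it can be activated further with Me2AlCl (CH2Cl2, −78 → −20 °C), so the same intramolecular Diels–Alder reaction should give the C9-aldehyde adduct F3. Addition of 2-(furan-3-yl)ethylmagnesium bromide F4 (from purchased 3-(2-bromoethyl)furan and Mg; THF, −78 °C, quench with dilute HCl) would give the C9 carbinol F5 as a mixture of epimers, and Dess–Martin oxidation converges on 21.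

2. Step 10. Acylation of the flanked secondary hydroxyl may be slow enough for the activated (Z)-dienoyl unit to isomerise to the (E)-isomer or to take up nucleophiles in a conjugate sense, giving geometrically mixed ester. The fallback sets out from 18 and returns at 20. Coupling of 18 (DCC, DMAP, CH2Cl2) with 2-[bis(2,2,2-trifluoroethoxy)phosphoryl]propanoic acid F6 (made by hydrogenolysis of its benzyl ester, H2, Pd/C) would give the phosphonate ester F7. A Still–Gennari olefination of F7 with acrolein 8 (KN(SiMe3)2, 18-crown-6, THF, −78 °C, the anion trapped at once with excess aldehyde) would then build the (Z)-diene on the substrate under kinetic control, so no activated (Z)-acid is ever handled.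

3. Step 14. Discrimination between the two secondary hydroxyls may be poor, or the silyl group may migrate from O8 to O7, which would put the acetate of step 15 on the wrong oxygen. The fallback sets out from 24 and returns at 27, skipping 25 and 26. Exhaustive acetylation (Ac2O, DMAP, pyridine) would give the 7,8-diacetate F8. Lipase-catalysed hydrolysis (Candida antarctica lipase B, phosphate buffer pH 7/acetone, rt) should then remove only the acetate of the unhindered (R)-configured methyl carbinol O8, the configuration such lipases prefer, and leave the hindered O7 acetate and the lactone intact.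

Further compounds
F1 | step 11 | (2E)-3-[(4S,5R,6R)-2,2-di-tert-butyl-5-hydroxy-6-methyl-1,3,2-dioxasilinan-4-yl]-2-methylprop-2-enal | O=C/C(C)=C/[C@@H]1O[Si](C(C)(C)C)(C(C)(C)C)O[C@H](C)[C@H]1O
F2 | step 11 | (4S,5R,6R)-2,2-di-tert-butyl-6-methyl-4-[(1E)-2-methyl-3-oxoprop-1-en-1-yl]-1,3,2-dioxasilinan-5-yl (2Z)-2-methylpenta-2,4-dienoate | O=C/C(C)=C/[C@@H]1O[Si](C(C)(C)C)(C(C)(C)C)O[C@H](C)[C@H]1OC(=O)C(/C)=C\C=C
F3 | step 11 | C9-aldehyde analogue of 21 (formyl in place of the 3-(furan-3-yl)propanoyl group on C10; same configurations) | C[C@H]1O[Si](C(C)(C)C)(C(C)(C)C)O[C@@H]2[C@@H]1OC(=O)[C@@]3(C)C=CC[C@](C)(C=O)[C@@H]23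
F4 | step 11 | 2-(furan-3-yl)ethylmagnesium bromide | Br[Mg]CCc1ccoc1
F5 | step 11 | C9 carbinol of 21 (3-(furan-3-yl)-1-hydroxypropyl on C10; both C9 epimers) | C[C@H]1O[Si](C(C)(C)C)(C(C)(C)C)O[C@@H]2[C@@H]1OC(=O)[C@@]3(C)C=CC[C@](C)(C(O)CCc4ccoc4)[C@@H]23
F6 | step 10 | 2-[bis(2,2,2-trifluoroethoxy)phosphoryl]propanoic acid | CC(C(=O)O)P(=O)(OCC(F)(F)F)OCC(F)(F)F
F7 | step 10 | (4S,5R,6R)-2,2-di-tert-butyl-4-[(1E)-5-(furan-3-yl)-2-methyl-3-oxopent-1-en-1-yl]-6-methyl-1,3,2-dioxasilinan-5-yl 2-[bis(2,2,2-trifluoroethoxy)phosphoryl]propanoate | O=C(CCc1ccoc1)/C(C)=C/[C@@H]1O[Si](C(C)(C)C)(C(C)(C)C)O[C@H](C)[C@H]1OC(=O)C(C)P(=O)(OCC(F)(F)F)OCC(F)(F)F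
F8 | step 14 | 7,8-diacetate of 24, (3S,3aR,4S,7aS)-3-[(1R,2R)-1,2-bis(acetyloxy)propyl]-4-[3-(furan-3-yl)propanoyl]-4,7a-dimethylhexahydro-2-benzofuran-1(3H)-one | CC(=O)O[C@H]([C@@H](C)OC(C)=O)[C@H]1OC(=O)[C@@]2(C)CCC[C@](C)(C(=O)CCc3ccoc3)[C@@H]12
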